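A direct plan would make the benzenoid ring in saturated form: a 5-aryl-cyclohexane-1,3-dione A1 (from 4-benzyloxybenzaldehyde, acetone and malonate) would be annulated with a nitroalkene A2 released in situ to give the tetrahydrobenzofuranone A3. A3 would then be dehydrogenated to the phenol A4, oxidised to the quinone A5, reductively methylated and debenzylated.
Its weakest points would be:
- The furan-forming annulation of A1 with A2 leaves the ring closure to chance. The β,γ-unsaturated nitroalkene can slip into conjugation with its ester, the adduct can stall before the nitro group is lost, and this nitroalkene has no close precedent.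
- The redox detour A3 → A4 → A5 → dimethyl ether spends three steps to add two O-methyl groups. The C7 oxygen comes from a nitroxyl-radical oxidation of late, electron-rich furan material that also carries an oxidisable CH2CO2Me group, which is the step one would least like to run there.
- The carbocycle itself costs the early steps and creates a racemic stereocentre (C6 of A3), only for the ring to be flattened afterwards.

Plan of the new route:
- The retrosynthesis cuts the C2–CH2 bond (late C–H alkylation) and then, in one operation, C4–C5, C6–C7 and C7–C7a of the benzenoid ring (Dötz benzannulation); C3a–C4 comes from a 3-furyllithium and a CO ligand.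
- The enabling feature is the pair of para oxygens on C4 and C7 that bracket C5–H and C6–aryl, with C7 bonded to the O-bearing C7a. C4(OMe) is a methoxycarbene carbon, C5–C6 a terminal arylalkyne, C7–O a CO ligand, and C3a–C7a the C3=C2 bond of a furan whose other ortho carbon is blocked by the future C3 methyl group.
- The furan ring comes first (bought as 3,4-dibromofuran); the benzenoid ring comes second and is aromatic as formed. The phenol ring arrives on the alkyne, so no biaryl coupling is needed.
- The weak steps do not arise: there is no furan annulation, no dehydrogenation, quinone or reductive methylation (both oxygens appear at the phenol level, already differentiated as OMe and OH), and no stereocentre ever exists.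

Key step: step 4

Step 1
Reactants: 1 4-ethynylphenol
Product: 2 (4-ethynylphenoxy)tri(propan-2-yl)silane
Conditions: i-Pr3SiCl, imidazole, DMF, rt
Reagents that add atoms: chlorotri(propan-2-yl)silane, CC(C)[Si](Cl)(C(C)C)C(C)C
Why: Imidazole-promoted O-silylation of the phenol should be clean because the terminal alkyne is inert, and the bulky silyl ether is chosen to survive warm THF, carbonate and radical conditions later.

Step 2
Reactants: 3 3,4-dibromofuran
Product: 5 3-bromo-4-methylfuran, via (4-bromofuran-3-yl)lithium 4 (not isolated)
Conditions: n-BuLi (1.0 equiv), THF, −78 °C; then MeI, −78 °C → rt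
Reagents that add atoms: iodomethane, CI
Why: Bromine–lithium exchange of one of the two equivalent C–Br bonds at −78 °C, where 3-furyllithiums keep their position, followed by SN2 methylation should give the unsymmetrical furan, and the symmetry of 3 removes any regiochemical question.

Step 3
Reactants: 5 3-bromo-4-methylfuran
Product: 8 pentacarbonyl[methoxy(4-methylfuran-3-yl)methylidene]chromium, via (4-methylfuran-3-yl)lithium 6 (not isolated), via lithium acylchromate 7 (not isolated)
Conditions: t-BuLi (2.0 equiv), Et2O, −78 °C; Cr(CO)6, −78 °C → rt; then Me3OBF4, CH2Cl2, 0 °C → rt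
Reagents that add atoms: hexacarbonylchromium, O=C=[Cr](=C=O)(=C=O)(=C=O)(=C=O)=C=O; trimethyloxonium tetrafluoroborate, C[O+](C)C.F[B-](F)(F)F
Why: Classical Fischer carbene synthesis, in which the 3-furyllithium from bromine–lithium exchange adds to a CO ligand of Cr(CO)6 and the acylchromate oxygen is methylated by the oxonium salt to give the methoxycarbene complex of zerovalent chromium; two equivalents of t-BuLi leave no alkyl bromide or alkyllithium to compete.

Step 4
Reactants: 8 pentacarbonyl[methoxy(4-methylfuran-3-yl)methylidene]chromium; 2 (4-ethynylphenoxy)tri(propan-2-yl)silane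
Product: 11 4-methoxy-3-methyl-6-{4-[tri(propan-2-yl)silyloxy]phenyl}-1-benzofuran-7-ol, via chromium-bound dienylketene 9 (not isolated), via tricarbonylchromium arene complex 10 (not isolated)
Conditions: 2 (1.5 equiv), THF (degassed), 55 °C; then air, MeCN, rt
Reagents that add atoms: none
Why: Thermal loss of one CO from 8 lets the alkyne coordinate and insert into the Cr=C bond with its unsubstituted carbon bonded to the carbene carbon (new C4–C5 bond), a CO ligand then inserts to give the chromium-bound dienylketene 9 (new C6–C7 bond), and 9 closes onto the free α-carbon of the furan and tautomerises to the phenol, held as the Cr(CO)3 complex 10 until air removes the metal. The closest known reaction type is the Dötz benzannulation of aryl- and furyl(methoxy)carbene complexes of chromium with terminal alkynes, which gives 4-methoxyphenols fused to the (hetero)arene. The one ring closed is the benzenoid ring, by a 6π electrocyclisation of the (E)-dienylketene (C7–C7a bond) followed by a proton shift; no stereocentre is formed. The step needs three selectivities: alkyne orientation, secured by the steric difference between H and aryl at the alkyne termini (aryl next to the CO-derived C7–OH, H next to C4–OMe); closure site, which is unique because the other furan carbon ortho to the carbene carries the methyl group that becomes C3–CH3; and CO insertion before ring closure, which a methoxycarbene of chromium bearing a furyl group in a donor solvent favours over cyclopentannulation. The two oxygens are delivered at the hydroquinone level and already differentiated as OMe and OH, so no later redox step is needed.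

Step 5
Reactants: 11 4-methoxy-3-methyl-6-{4-[tri(propan-2-yl)silyloxy]phenyl}-1-benzofuran-7-ol
Product: 12 [4-(4,7-dimethoxy-3-methyl-1-benzofuran-6-yl)phenoxy]tri(propan-2-yl)silane
Conditions: MeI, K2CO3, acetone, 50 °C
Reagents that add atoms: iodomethane, CI
Why: Williamson O-methylation of the only free phenol should proceed without touching the hindered aryl silyl ether, which is stable to carbonate in dry acetone.

Step 6
Reactants: 13 potassium O-ethyl carbonodithioate; 14 methyl bromoacetate
Product: 15 methyl 2-[(ethoxycarbonothioyl)sulfanyl]acetate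
Conditions: acetone, 0 °C → rt
Reagents that add atoms: none
Why: SN2 displacement of the α-bromo ester by the xanthate sulfur gives the radical precursor for step 7.

Step 7
Reactants: 12 [4-(4,7-dimethoxy-3-methyl-1-benzofuran-6-yl)phenoxy]tri(propan-2-yl)silane; 15 methyl 2-[(ethoxycarbonothioyl)sulfanyl]acetate
Product: 16 methyl 2-(4,7-dimethoxy-3-methyl-6-{4-[tri(propan-2-yl)silyloxy]phenyl}-1-benzofuran-2-yl)acetate
Conditions: 15 (2 equiv), dilauroyl peroxide (1.5 equiv, in portions), 1,2-dichloroethane, reflux, Ar
Reagents that add atoms: none
Why: Oxidative xanthate-transfer radical alkylation of a heteroarene, in which the undecyl radical from the peroxide releases the electrophilic CH2CO2Me radical from 15, this adds to C2 of the benzofuran (the only position giving a tertiary benzylic radical), and the peroxide oxidises the adduct to the cation, which loses the C2 proton to restore the furan.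

Step 8
Reactants: 16 methyl 2-(4,7-dimethoxy-3-methyl-6-{4-[tri(propan-2-yl)silyloxy]phenyl}-1-benzofuran-2-yl)acetate
Product: 17 phenylcandilide B (methyl 2-[6-(4-hydroxyphenyl)-4,7-dimethoxy-3-methyl-1-benzofuran-2-yl]acetate)
Conditions: Bu4NF, AcOH, THF, 0 °C
Reagents that add atoms: none
Why: Fluoride cleavage of the aryl silyl ether, buffered with acetic acid so that the liberated phenoxide is protonated at once, should leave the methyl ester and the two methyl ethers untouched.

Compound list
1 | 4-ethynylphenol | C#Cc1ccc(O)cc1 | starting material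
2 | (4-ethynylphenoxy)tri(propan-2-yl)silane | C#Cc1ccc(O[Si](C(C)C)(C(C)C)C(C)C)cc1 | intermediate
3 | 3,4-dibromofuran | Brc1cocc1Br | starting material
4 | (4-bromofuran-3-yl)lithium (formed in situ) | [Li]c1cocc1Br | intermediate
5 | 3-bromo-4-methylfuran | Cc1cocc1Br | intermediate
6 | (4-methylfuran-3-yl)lithium (formed in situ) | [Li]c1cocc1C | intermediate
7 | lithium pentacarbonyl[(4-methylfuran-3-yl)(oxido)methylidene]chromate (acylchromate of zerovalent chromium; formed in situ) | [Li+].Cc1cocc1C([O-])=[Cr](=C=O)(=C=O)(=C=O)(=C=O)=C=O | intermediate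
8 | pentacarbonyl[methoxy(4-methylfuran-3-yl)methylidene]chromium | COC(c1cocc1C)=[Cr](=C=O)(=C=O)(=C=O)(=C=O)=C=O | intermediate
9 | tricarbonylchromium complex of (3E)-4-methoxy-4-(4-methylfuran-3-yl)-2-{4-[tri(propan-2-yl)silyloxy]phenyl}buta-1,3-dien-1-one (formed in situ) | CO/C(=C/C(=C=O)c1ccc(O[Si](C(C)C)(C(C)C)C(C)C)cc1)c1cocc1C.[Cr].[C-]#[O+].[C-]#[O+].[C-]#[O+] | intermediate
10 | tricarbonyl(η6-arene)chromium complex of 11 (formed in situ) | Cc1coc2c(O)c(-c3ccc(O[Si](C(C)C)(C(C)C)C(C)C)cc3)cc(OC)c12.[Cr].[C-]#[O+].[C-]#[O+].[C-]#[O+] | intermediate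
11 | 4-methoxy-3-methyl-6-{4-[tri(propan-2-yl)silyloxy]phenyl}-1-benzofuran-7-ol | Cc1coc2c(O)c(-c3ccc(O[Si](C(C)C)(C(C)C)C(C)C)cc3)cc(OC)c12 | intermediate
12 | [4-(4,7-dimethoxy-3-methyl-1-benzofuran-6-yl)phenoxy]tri(propan-2-yl)silane | Cc1coc2c(OC)c(-c3ccc(O[Si](C(C)C)(C(C)C)C(C)C)cc3)cc(OC)c12 | intermediate
13 | potassium O-ethyl carbonodithioate | CCOC(=S)[S-].[K+] | starting material
14 | methyl bromoacetate | COC(=O)CBr | starting material
15 | methyl 2-[(ethoxycarbonothioyl)sulfanyl]acetate | CCOC(=S)SCC(=O)OC | intermediate
16 | methyl 2-(4,7-dimethoxy-3-methyl-6-{4-[tri(propan-2-yl)silyloxy]phenyl}-1-benzofuran-2-yl)acetate | COC(=O)Cc1oc2c(OC)c(-c3ccc(O[Si](C(C)C)(C(C)C)C(C)C)cc3)cc(OC)c2c1C | intermediate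
17 | phenylcandilide B, methyl 2-[6-(4-hydroxyphenyl)-4,7-dimethoxy-3-methyl-1-benzofuran-2-yl]acetate (achiral) | COC(=O)Cc1oc2c(OC)c(-c3ccc(O)cc3)cc(OC)c2c1C | target

Total step count: 8 (steps 1 and 6 are one-step preparations of the alkyne partner and of the radical precursor).
Longest linear sequence: 6 steps (3 → 5 → 8 → 11 → 12 → 16 → 17).

Steps most likely to fail

Step 4. The free hydroquinone monoether could be lost while the metal is removed, through further oxidation by air or incomplete decomplexation. The fallback would set out from 8 and 2 with the same benzannulation but would give up the phenol on purpose. Oxidative work-up of the crude complex 10 with (NH4)2Ce(NO3)6 (tetravalent cerium) in aqueous MeCN would give 3-methyl-6-{4-[tri(propan-2-yl)silyloxy]phenyl}-1-benzofuran-4,7-dione F1, which is stable to air and chromatography. Reduction with Na2S2O4 would give 3-methyl-6-{4-[tri(propan-2-yl)silyloxy]phenyl}-1-benzofuran-4,7-diol F2, and double O-methylation in the same flask (Me2SO4, K2CO3, acetone) would come back to the route at 12, so that step 5 would be skipped.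

Step 7. The radical addition could show poor site selectivity (attack on the electron-rich benzenoid ring, or a second alkylation at the new benzylic CH2), or the chain could stall. The fallback would set out from 12. Deprotonation at C2, the most acidic ring C–H (n-BuLi, THF, −78 °C), would give {4,7-dimethoxy-3-methyl-6-{4-[tri(propan-2-yl)silyloxy]phenyl}-1-benzofuran-2-yl}lithium F3. Quenching with I2 would give {4-[2-iodo-4,7-dimethoxy-3-methyl-1-benzofuran-6-yl]phenoxy}tri(propan-2-yl)silane F4. Cross-coupling of F4 with the Reformatsky reagent BrZnCH2CO2Me (Pd2(dba)3, XPhos, THF, 60 °C) would return to the route at 16.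

Step 3. Lithium could migrate from C3 to an α-position of the furan during the slow, heterogeneous capture by Cr(CO)6, which would deliver an isomeric 2-furyl carbene. The fallback would reverse the polarity of the carbene synthesis and set out from 6, generated from 5 as before. Trapping at once with CO2 at −78 °C would give 4-methylfuran-3-carboxylic acid F5, and (COCl)2 with catalytic DMF would give 4-methylfuran-3-carbonyl chloride F6. Acylation of K2Cr(CO)5 (from Cr(CO)6 and KC8, THF, −78 °C) would give potassium pentacarbonyl[(4-methylfuran-3-yl)(oxido)methylidene]chromate F7, and O-methylation with Me3OBF4 would come back to the route at 8.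

Further compounds
F1 | step 4 | 3-methyl-6-{4-[tri(propan-2-yl)silyloxy]phenyl}-1-benzofuran-4,7-dione | Cc1coc2c1C(=O)C=C(c1ccc(O[Si](C(C)C)(C(C)C)C(C)C)cc1)C2=O
F2 | step 4 | 3-methyl-6-{4-[tri(propan-2-yl)silyloxy]phenyl}-1-benzofuran-4,7-diol | Cc1coc2c(O)c(-c3ccc(O[Si](C(C)C)(C(C)C)C(C)C)cc3)cc(O)c12
F3 | step 7 | {4,7-dimethoxy-3-methyl-6-{4-[tri(propan-2-yl)silyloxy]phenyl}-1-benzofuran-2-yl}lithium | [Li]c1oc2c(OC)c(-c3ccc(O[Si](C(C)C)(C(C)C)C(C)C)cc3)cc(OC)c2c1C
F4 | step 7 | {4-[2-iodo-4,7-dimethoxy-3-methyl-1-benzofuran-6-yl]phenoxy}tri(propan-2-yl)silane | Cc1c(I)oc2c(OC)c(-c3ccc(O[Si](C(C)C)(C(C)C)C(C)C)cc3)cc(OC)c12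
F5 | step 3 | 4-methylfuran-3-carboxylic acid | Cc1cocc1C(=O)O
F6 | step 3 | 4-methylfuran-3-carbonyl chloride | Cc1cocc1C(Cl)=O
F7 | step 3 | potassium pentacarbonyl[(4-methylfuran-3-yl)(oxido)methylidene]chromate | [K+].Cc1cocc1C([O-])=[Cr](=C=O)(=C=O)(=C=O)(=C=O)=C=O
A1 | direct plan | 5-[4-(benzyloxy)phenyl]cyclohexane-1,3-dione | O=C1CC(=O)CC(c2ccc(OCc3ccccc3)cc2)C1
A2 | direct plan | methyl (E)-3-nitropent-3-enoate | C/C=C(\CC(=O)OC)[N+](=O)[O-]
A3 | direct plan | methyl 2-[6-(4-benzyloxyphenyl)-3-methyl-4-oxo-4,5,6,7-tetrahydro-1-benzofuran-2-yl]acetate (racemic at C6) | COC(=O)Cc1oc2c(c1C)C(=O)CC(c1ccc(OCc3ccccc3)cc1)C2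
A4 | direct plan | methyl 2-[6-(4-benzyloxyphenyl)-4-hydroxy-3-methyl-1-benzofuran-2-yl]acetate | COC(=O)Cc1oc2cc(-c3ccc(OCc4ccccc4)cc3)cc(O)c2c1C
A5 | direct plan | methyl 2-[6-(4-benzyloxyphenyl)-3-methyl-4,7-dioxo-4,7-dihydro-1-benzofuran-2-yl]acetate | COC(=O)Cc1oc2c(c1C)C(=O)C=C(c1ccc(OCc3ccccc3)cc1)C2=O
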